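**Retrosynthetic overview**

1. The (Z)-p-coumarate is attached last at O-15 by a Z-selective Horner–Wadsworth–Emmons reaction of a C-15 phosphonoacetate; the equatorial C-2 alcohol comes from a C-2 ketone by dissolving-metal reduction.
2. Key disconnection: the C-9–C-10 bond and the size of ring A. The bicyclic C-2 ketone is traced to a 1-hydroxybicyclo[3.1.0]hexane (cyclopentane C-2, C-3, C-4, C-5, C-10; cyclopropane carbon C-1) that carries the whole side chain on C-5. One anodic oxidation enlarges this cyclopentane to ring A and closes ring B as labdane biosynthesis does.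
3. Enabling feature: in ring A the oxygen-bearing C-2 and the quaternary, methyl-bearing C-10 are 1,3-related across the C-1 methylene (the pattern left by an oxidised cyclopropanol). C-10 is also linked through C-5, C-6 and C-7 to the C-8=C-9 unit of ring B, so a C-10 cation is the monocyclic cation of labdane biosynthesis.
4. The cyclopropanol comes from 2,4,4-trimethylcyclopent-2-enone by asymmetric conjugate addition of the side-chain Grignard reagent (sets C-5), enolate silylation and cyclopropanation. The side chain (C-6 to C-16, E-alkene, C-13 stereocentre) comes from (S)-citronellol by a Julia–Johnson olefin synthesis.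
5. Ring order: cyclopentane (bought) → ring A (one-carbon ring expansion) and ring B (6-endo cation–olefin closure) in the same step.

Key step: step 9

Remark: atoms are numbered as in labdane (ring A: C-1 to C-5 and C-10; ring B: C-5 to C-10; side chain C-11 to C-16; C-17 on C-8; C-18 and C-19 on C-4; C-20 on C-10), and compounds 1, 8, 20 and 22 are taken as commercial.

**Route**

Step 1
Reactants: 1 (S)-citronellol
Product: 2 benzyl (3S)-3,7-dimethyloct-6-en-1-yl ether
Conditions: NaH, BnBr, Bu4NI (cat.), THF, 0 °C → rt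
Reagents that add atoms: benzyl bromide BrCc1ccccc1
Why: Williamson etherification of the primary alkoxide protects O-15 with a group that survives the organometallic, oxidative and cationic steps and falls in step 10; the C-13 stereocentre comes from the chiral pool and is never touched.

Step 2
Reactants: 2 benzyl (3S)-3,7-dimethyloct-6-en-1-yl ether
Product: 3 (4S)-6-(benzyloxy)-4-methylhexanal
Conditions: O3, CH2Cl2, −78 °C; then Me2S, −78 °C → rt
Reagents that add atoms: ozone [O-][O+]=O
Why: Ozonolysis with reductive work-up cleaves the only alkene and leaves the aldehyde carbon that becomes C-9.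

Step 3
Reactants: 3 (4S)-6-(benzyloxy)-4-methylhexanal
Product: 4 (6S)-8-(benzyloxy)-2,6-dimethyloct-1-en-3-ol (both C-3 epimers)
Conditions: CH2=C(CH3)MgBr, THF, −78 → 0 °C; then sat. aq. NH4Cl
Reagents that add atoms: isopropenylmagnesium bromide CC(=C)[Mg]Br
Why: Grignard 1,2-addition brings in C-8, C-17 and C-7; the carbinol configuration is of no consequence because C-9 becomes sp2 in step 5.

Step 4
Reactants: 4 (6S)-8-(benzyloxy)-2,6-dimethyloct-1-en-3-ol
Product: 5 (4S)-6-(benzyloxy)-4-methyl-1-(1-methylcyclopropyl)hexan-1-ol (both C-1 epimers)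
Conditions: Et2Zn, CH2I2, CH2Cl2, 0 °C → rt
Reagents that add atoms: diiodomethane ICI
Why: Hydroxyl-directed Simmons–Smith cyclopropanation of the 1,1-disubstituted allylic alcohol adds the carbon that becomes C-6.

Step 5
Reactants: 5 (4S)-6-(benzyloxy)-4-methyl-1-(1-methylcyclopropyl)hexan-1-ol
Product: 7 (3E,7S)-9-(benzyloxy)-1-bromo-3,7-dimethylnon-3-ene, via cyclopropylcarbinyl bromide 6 (not isolated)
Conditions: PBr3, LiBr, 2,4,6-collidine, Et2O, −40 → 0 °C; then ZnBr2, Et2O, 0 °C → rt
Reagents that add atoms: phosphorus tribromide BrP(Br)Br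
Why: Julia–Johnson olefin synthesis: ZnBr2 re-ionises the secondary cyclopropylcarbinyl bromide and bromide opens the ring of the bisected cation, in which the chain lies away from the ring, so the primary homoallylic bromide with the E-trisubstituted C-8=C-9 alkene should be the thermodynamic sink.

Step 6
Reactants: 8 2,4,4-trimethylcyclopentan-1-one (racemic)
Product: 9 2,4,4-trimethylcyclopent-2-en-1-one
Conditions: IBX, DMSO/fluorobenzene, 70 °C
Reagents that add atoms: none
Why: α,β-Dehydrogenation of a ketone with IBX; only the C-2/C-3 enone can form because the other α-carbon is flanked by the quaternary carbon.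

Step 7
Reactants: 7 (3E,7S)-9-(benzyloxy)-1-bromo-3,7-dimethylnon-3-ene; 9 2,4,4-trimethylcyclopent-2-en-1-one
Product: 12 {[(3S)-3-[(3E,7S)-9-(benzyloxy)-3,7-dimethylnon-3-en-1-yl]-2,4,4-trimethylcyclopent-1-en-1-yl]oxy}trimethylsilane, via Grignard reagent 10 (not isolated), via magnesium enolate 11 (not isolated)
Conditions: Mg, Et2O, rt; then 9, CuBr·SMe2 (5 mol %), the Josiphos ligand 1-[2-(dicyclohexylphosphino)ferrocenyl]ethyldiphenylphosphine (6 mol %, enantiomer giving 3S in 12), t-BuOMe, −78 °C; then TMSCl, Et3N, DMPU, −78 → 0 °C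
Reagents that add atoms: chlorotrimethylsilane C[Si](C)(C)Cl
Why: Copper-catalysed asymmetric conjugate addition of a Grignard reagent to a cyclic enone followed by O-silylation of the magnesium enolate: the chiral ferrocenyl diphosphine–CuBr complex selects the enone face and so sets the C-5 stereocentre (3S in 12), 2-methylcyclopent-2-enone being the closest documented substrate, and the trap fixes the tetrasubstituted C-2=C-10 enol ether regiospecifically.

Step 8
Reactants: 12 {[(3S)-3-[(3E,7S)-9-(benzyloxy)-3,7-dimethylnon-3-en-1-yl]-2,4,4-trimethylcyclopent-1-en-1-yl]oxy}trimethylsilane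
Product: 14 (1R,4S,5R)-4-[(3E,7S)-9-(benzyloxy)-3,7-dimethylnon-3-en-1-yl]-3,3,5-trimethylbicyclo[3.1.0]hexan-1-ol, via siloxycyclopropane 13 (not isolated)
Conditions: Et2Zn, CH2I2, Et2O, 0 °C → rt; then K2CO3 (cat.), MeOH, 0 °C
Reagents that add atoms: diiodomethane ICI
Why: Simmons–Smith cyclopropanation of the electron-rich silyl enol ether, which should react faster than the isolated trisubstituted alkene and anti to the C-5 chain, then mild methanolysis of the silyl ether; both new stereocentres are erased in step 9.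

Step 9
Reactants: 14 (1R,4S,5R)-4-[(3E,7S)-9-(benzyloxy)-3,7-dimethylnon-3-en-1-yl]-3,3,5-trimethylbicyclo[3.1.0]hexan-1-ol
Product: 18 (5S,9S,10S,13S)-15-(benzyloxy)labd-7-en-2-one, via C-10 radical 15 (not isolated), via C-10 cation 16 (not isolated), via C-8 cation 17 (not isolated)
Conditions: undivided cell, graphite anode, Pt cathode, constant current (about 2.1 F/mol), Bu4NPF6, 2,6-lutidine (0.5 equiv), CH2Cl2/HFIP (4:1), 0 °C
Reagents that add atoms: none
Why: Proposed new method: base-assisted anodic oxidation of the tertiary cyclopropanol should give an alkoxyl radical whose internal C-2–C-10 bond breaks to the ring-expanded tertiary radical 15, which is oxidised at the electrode to cation 16 in the manner of a Hofer–Moest radical-to-cation crossover and captured by the C-8=C-9 alkene to give cation 17, while proton reduction at the cathode balances the cell. The closest known reactions are the FeCl3-mediated oxidative ring expansion of 1-siloxybicyclo[n.1.0]alkanes with its tandem radical-cyclisation variants, and the acid-induced closure of monocyclic 2,2,6-trimethylcyclohexyl cations to trans-decalins, which the second half of the cascade copies from labdane biosynthesis. Ring A is not closed but enlarged from five to six atoms by β-scission of the cyclopropane bond, and ring B closes by 6-endo-trig Markovnikov attack of C-9 on C-10 through a chair-like transition state. C-10 is controlled by the C-5 stereocentre, whose equatorial chain reaches the cation face that leaves the methyl group axial (trans ring fusion), and C-9 is controlled by the E-geometry of the alkene, which places C-11 equatorial. The step needs internal rather than external cyclopropane cleavage (secured by the tertiary radical and the relief of bicyclic strain), oxidation of the carbinol before the alkene (secured by proton-coupled electron transfer to lutidine at low potential) and ring closure before proton loss from 16 to the enone (secured by the six-membered intramolecular capture in a weakly basic, cation-stabilising medium). Loss of the axial H-7 from 17 should then give mainly the endocyclic C-7=C-8 alkene.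

Step 10
Reactants: 18 (5S,9S,10S,13S)-15-(benzyloxy)labd-7-en-2-one
Product: 19 (2S,5S,9S,10S,13S)-labd-7-ene-2,15-diol
Conditions: Li, NH3(l), THF, t-BuOH, −78 → −33 °C; then NH4Cl
Reagents that add atoms: none
Why: Dissolving-metal (Birch-type) reduction protonates the ketyl-derived carbanion under thermodynamic control to the equatorial 2α-alcohol (hydride reagents would attack anti to the syn-axial C-19 and C-20 methyl groups and give the axial epimer) and cleaves the benzyl ether in the same operation, the isolated trisubstituted alkene being inert.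

Step 11
Reactants: 19 (2S,5S,9S,10S,13S)-labd-7-ene-2,15-diol; 20 2-(diphenoxyphosphoryl)acetic acid
Product: 21 (2S,5S,9S,10S,13S)-2-hydroxylabd-7-en-15-yl 2-(diphenoxyphosphoryl)acetate
Conditions: 20 (1.05 equiv), EDC·HCl, DMAP (cat.), CH2Cl2, −20 → 0 °C
Reagents that add atoms: none
Why: Steglich-type carbodiimide esterification; the unhindered primary C-15 hydroxyl should be acylated well before the ring secondary C-2 hydroxyl at low temperature with one equivalent of acid.

Step 12
Reactants: 21 (2S,5S,9S,10S,13S)-2-hydroxylabd-7-en-15-yl 2-(diphenoxyphosphoryl)acetate; 22 4-[(tert-butyldimethylsilyl)oxy]benzaldehyde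
Product: 23 (2S,5S,9S,10S,13S)-2-hydroxylabd-7-en-15-yl (2Z)-3-{4-[(tert-butyldimethylsilyl)oxy]phenyl}prop-2-enoate
Conditions: 22, NaI, DBU, THF, −78 → 0 °C, dark
Reagents that add atoms: none
Why: Horner–Wadsworth–Emmons olefination with a diaryl phosphonoacetate: the electron-poor aryloxy groups speed collapse of the kinetic adduct so that the Z-cinnamate should predominate, and NaI/DBU is mild enough for the free C-2 hydroxyl.

Step 13
Reactants: 23 (2S,5S,9S,10S,13S)-2-hydroxylabd-7-en-15-yl (2Z)-3-{4-[(tert-butyldimethylsilyl)oxy]phenyl}prop-2-enoate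
Product: 24 (2S,5S,9S,10S,13S)-2-hydroxylabd-7-en-15-yl (2Z)-3-(4-hydroxyphenyl)prop-2-enoate (CNP0301213.1)
Conditions: TBAF, AcOH, THF, 0 °C, dark
Reagents that add atoms: none
Why: Fluoride cleaves the aryl silyl ether, and acetic acid buffers the phenoxide so that the Z-enoate should neither isomerise nor transesterify.

**Compound list**

1 | (S)-citronellol [(3S)-3,7-dimethyloct-6-en-1-ol] | OCC[C@@H](C)CCC=C(C)C | starting material
2 | benzyl (3S)-3,7-dimethyloct-6-en-1-yl ether | CC(C)=CCC[C@H](C)CCOCc1ccccc1 | intermediate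
3 | (4S)-6-(benzyloxy)-4-methylhexanal | O=CCC[C@H](C)CCOCc1ccccc1 | intermediate
4 | (6S)-8-(benzyloxy)-2,6-dimethyloct-1-en-3-ol (both C-3 epimers) | C=C(C)C(O)CC[C@H](C)CCOCc1ccccc1 | intermediate
5 | (4S)-6-(benzyloxy)-4-methyl-1-(1-methylcyclopropyl)hexan-1-ol (both C-1 epimers) | CC1(CC1)C(O)CC[C@H](C)CCOCc1ccccc1 | intermediate
6 | 1-[(4S)-6-(benzyloxy)-1-bromo-4-methylhexyl]-1-methylcyclopropane (not isolated) | CC1(CC1)C(Br)CC[C@H](C)CCOCc1ccccc1 | intermediate
7 | (3E,7S)-9-(benzyloxy)-1-bromo-3,7-dimethylnon-3-ene | BrCC/C(C)=C/CC[C@H](C)CCOCc1ccccc1 | intermediate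
8 | 2,4,4-trimethylcyclopentan-1-one (racemic) | CC1CC(C)(C)CC1=O | starting material
9 | 2,4,4-trimethylcyclopent-2-en-1-one | CC1=CC(C)(C)CC1=O | intermediate
10 | [(3E,7S)-9-(benzyloxy)-3,7-dimethylnon-3-en-1-yl]magnesium bromide (not isolated) | Br[Mg]CC/C(C)=C/CC[C@H](C)CCOCc1ccccc1 | intermediate
11 | bromomagnesium (3S)-3-[(3E,7S)-9-(benzyloxy)-3,7-dimethylnon-3-en-1-yl]-2,4,4-trimethylcyclopent-1-en-1-olate (not isolated) | Br[Mg]OC1=C(C)[C@@H](CC/C(C)=C/CC[C@H](C)CCOCc2ccccc2)C(C)(C)C1 | intermediate
12 | {[(3S)-3-[(3E,7S)-9-(benzyloxy)-3,7-dimethylnon-3-en-1-yl]-2,4,4-trimethylcyclopent-1-en-1-yl]oxy}trimethylsilane | C[Si](C)(C)OC1=C(C)[C@@H](CC/C(C)=C/CC[C@H](C)CCOCc2ccccc2)C(C)(C)C1 | intermediate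
13 | {[(1R,4S,5R)-4-[(3E,7S)-9-(benzyloxy)-3,7-dimethylnon-3-en-1-yl]-3,3,5-trimethylbicyclo[3.1.0]hexan-1-yl]oxy}trimethylsilane (not isolated) | C[Si](C)(C)O[C@@]12C[C@]1(C)[C@@H](CC/C(C)=C/CC[C@H](C)CCOCc1ccccc1)C(C)(C)C2 | intermediate
14 | (1R,4S,5R)-4-[(3E,7S)-9-(benzyloxy)-3,7-dimethylnon-3-en-1-yl]-3,3,5-trimethylbicyclo[3.1.0]hexan-1-ol | O[C@@]12C[C@]1(C)[C@@H](CC/C(C)=C/CC[C@H](C)CCOCc1ccccc1)C(C)(C)C2 | intermediate
15 | C-10 radical: 6-[(3E,7S)-9-(benzyloxy)-3,7-dimethylnon-3-en-1-yl]-1,5,5-trimethyl-3-oxocyclohexyl radical, chain-bearing carbon configured as in 14 (not isolated) | C[C]1CC(=O)CC(C)(C)[C@@H]1CC/C(C)=C/CC[C@H](C)CCOCc1ccccc1 | intermediate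
16 | C-10 cation: 6-[(3E,7S)-9-(benzyloxy)-3,7-dimethylnon-3-en-1-yl]-1,5,5-trimethyl-3-oxocyclohexyl cation, chain-bearing carbon configured as in 14 (not isolated) | C[C+]1CC(=O)CC(C)(C)[C@@H]1CC/C(C)=C/CC[C@H](C)CCOCc1ccccc1 | intermediate
17 | C-8 cation: (5S,9S,10R,13S)-15-(benzyloxy)-2-oxolabdan-8-yl cation (not isolated) | C[C+]1CC[C@H]2C(C)(C)CC(=O)C[C@]2(C)[C@H]1CC[C@H](C)CCOCc1ccccc1 | intermediate
18 | (5S,9S,10S,13S)-15-(benzyloxy)labd-7-en-2-one [(4aS,8S,8aS)-8-[(3S)-5-(benzyloxy)-3-methylpentyl]-4,4,7,8a-tetramethyl-3,4,4a,5,8,8a-hexahydronaphthalen-2(1H)-one] | CC1=CC[C@H]2C(C)(C)CC(=O)C[C@]2(C)[C@H]1CC[C@H](C)CCOCc1ccccc1 | intermediate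
19 | (2S,5S,9S,10S,13S)-labd-7-ene-2,15-diol (2α-hydroxy, trans-decalin) | CC1=CC[C@H]2C(C)(C)C[C@H](O)C[C@]2(C)[C@H]1CC[C@H](C)CCO | intermediate
20 | 2-(diphenoxyphosphoryl)acetic acid | OC(=O)CP(=O)(Oc1ccccc1)Oc1ccccc1 | starting material
21 | (2S,5S,9S,10S,13S)-2-hydroxylabd-7-en-15-yl 2-(diphenoxyphosphoryl)acetate | CC1=CC[C@H]2C(C)(C)C[C@H](O)C[C@]2(C)[C@H]1CC[C@H](C)CCOC(=O)CP(=O)(Oc1ccccc1)Oc1ccccc1 | intermediate
22 | 4-[(tert-butyldimethylsilyl)oxy]benzaldehyde | O=Cc1ccc(O[Si](C)(C)C(C)(C)C)cc1 | starting material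
23 | (2S,5S,9S,10S,13S)-2-hydroxylabd-7-en-15-yl (2Z)-3-{4-[(tert-butyldimethylsilyl)oxy]phenyl}prop-2-enoate | CC1=CC[C@H]2C(C)(C)C[C@H](O)C[C@]2(C)[C@H]1CC[C@H](C)CCOC(=O)/C=C\c1ccc(O[Si](C)(C)C(C)(C)C)cc1 | intermediate
24 | (2S,5S,9S,10S,13S)-2-hydroxylabd-7-en-15-yl (2Z)-3-(4-hydroxyphenyl)prop-2-enoate (CNP0301213.1) | CC1=CC[C@H]2C(C)(C)C[C@H](O)C[C@]2(C)[C@H]1CC[C@H](C)CCOC(=O)/C=C\c1ccc(O)cc1 | target

**Step count and risks**

Total step count: 13.
Longest linear sequence: 12 steps (steps 1–5 and 7–13, from (S)-citronellol).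

Steps most likely to fail:

Step 9 (Proposed new method). The anode may oxidise the side-chain alkene in competition with the cyclopropanol. Cation 16 may lose a proton to the conjugated enone before it closes ring B. Cation 17 may lose its proton toward C-17 or C-9 instead of C-7. Fallback: the oxidation and the ring closure are separated with known chemistry. The fallback sets out from siloxycyclopropane 13, isolated by leaving out the methanolysis in step 8. Treatment of 13 with anhydrous FeCl3 in DMF at 0 °C (oxidative ring expansion of a siloxycyclopropane) should give the tertiary β-chloro ketone (4S)-4-[(3E,7S)-9-(benzyloxy)-3,7-dimethylnon-3-en-1-yl]-3-chloro-3,5,5-trimethylcyclohexan-1-one F1 as a mixture of C-3 epimers. Crude F1 is then ionised (HFIP/CH2Cl2 with 2,6-di-tert-butylpyridine, −40 °C → 0 °C, or SnCl4 in CH2Cl2 at −78 °C) to the same cation 16. Its cation–olefin cyclisation brings the route back at ketone 18.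

Step 7. Addition at the β-carbon of 9 may be slow and poorly face-selective, because this carbon is flanked by the α-methyl group and the gem-dimethyl carbon, and uncatalysed background addition may erode the induction further. Fallback: the methyl group is introduced after the conjugate addition. Grignard reagent 10 (from bromide 7) is added under the same CuBr·SMe2/ferrocenyl diphosphine catalysis (with the ligand enantiomer that delivers the 3R enolate) to commercial 4,4-dimethylcyclopent-2-en-1-one, an α-unsubstituted enone of the class for which this reaction is best documented. This should give bromomagnesium (3R)-3-[(3E,7S)-9-(benzyloxy)-3,7-dimethylnon-3-en-1-yl]-4,4-dimethylcyclopent-1-en-1-olate F2. F2 is methylated in the same flask with MeI/DMPU, anti to the new side chain, to (2R,3R)-3-[(3E,7S)-9-(benzyloxy)-3,7-dimethylnon-3-en-1-yl]-2,4,4-trimethylcyclopentan-1-one F3. F3 is silylated under equilibrating conditions (TMSCl, NaI, Et3N, MeCN, rt) to the more substituted enol ether, which brings the route back at 12.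

Step 8. The zinc carbenoid may also cyclopropanate the trisubstituted side-chain alkene, and the zinc iodide formed may cleave the silyl enol ether before it reacts. Fallback: the enolate is cyclopropanated with a samarium carbenoid, which leaves isolated alkenes untouched. Silyl enol ether 12 is cleaved with MeLi (THF, 0 °C) to lithium (3S)-3-[(3E,7S)-9-(benzyloxy)-3,7-dimethylnon-3-en-1-yl]-2,4,4-trimethylcyclopent-1-en-1-olate F4. F4 is treated with SmI2 and CH2I2 (THF, −78 °C → rt), which after aqueous work-up should give cyclopropanol 14 directly.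

Further compounds
F1 | step 9 | (4S)-4-[(3E,7S)-9-(benzyloxy)-3,7-dimethylnon-3-en-1-yl]-3-chloro-3,5,5-trimethylcyclohexan-1-one (C-3 epimers) | CC1(Cl)CC(=O)CC(C)(C)[C@@H]1CC/C(C)=C/CC[C@H](C)CCOCc1ccccc1
F2 | step 7 | bromomagnesium (3R)-3-[(3E,7S)-9-(benzyloxy)-3,7-dimethylnon-3-en-1-yl]-4,4-dimethylcyclopent-1-en-1-olate | Br[Mg]OC1=C[C@@H](CC/C(C)=C/CC[C@H](C)CCOCc2ccccc2)C(C)(C)C1
F3 | step 7 | (2R,3R)-3-[(3E,7S)-9-(benzyloxy)-3,7-dimethylnon-3-en-1-yl]-2,4,4-trimethylcyclopentan-1-one | C[C@H]1C(=O)CC(C)(C)[C@@H]1CC/C(C)=C/CC[C@H](C)CCOCc1ccccc1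
F4 | step 8 | lithium (3S)-3-[(3E,7S)-9-(benzyloxy)-3,7-dimethylnon-3-en-1-yl]-2,4,4-trimethylcyclopent-1-en-1-olate | [Li]OC1=C(C)[C@@H](CC/C(C)=C/CC[C@H](C)CCOCc2ccccc2)C(C)(C)C1
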